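**Plan**
Retrosynthesis: cut the angelate at O–C2. Cut ring A at C2–C3 and C4–O in one Prins transform (cis-1,3-diol ⇒ aldehyde carbon C2 on C1 plus isopropenyl C3=C4(C15) on C5). Then cut C11–CH3, the ether bond O–C11, the C5–isopropenyl bond, C1–C2 with C10–CH3, and the lactone bond C7–C11, back to (R)-4-hydroxycyclohept-2-enone.
Forward: ring B is bought as cyclohepta-1,3-diene. The lactone (ring D) is fused on by Ueno–Stork radical cyclisation, the ether bridge (ring C) by carbenoid O–H insertion, and ring A is closed last by an acylal Prins cyclisation relayed through a temporary acetoxonium ring; deacetylation and angeloylation finish.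
Stereochemistry: C8 from a catalytic asymmetric Kornblum–DeLaMare desymmetrisation. C7 follows from the O-tether. C10 and C5 come from additions anti to the cis-fused lactone. C11 is dictated by the cage (only cis fusion possible). C2 and C4 are set together in the key step.
Enabling feature: the 1,3-dioxygenated C2–C3–C4 unit of ring A is a Prins retron. C1 and the fully substituted bridgehead C5 of the rigid ether/lactone cage (rings B, C, D) hold the aldehyde and the 1,1-disubstituted alkene gauche and on defined faces.

Key step: step 13

Remark: ring carbons carry guaiane numbers in all intermediates (ring A C1–C5; ring B C1, C5–C10; C11 with methyl C13 and lactone carbonyl C12 on C7; C14 on C10; C15 on C4). The acetal carbon in 4–7 is an inconsequential mixture of epimers.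

Step 1
Reactants: 1 cyclohepta-1,3-diene
Product: 2 6,7-dioxabicyclo[3.2.2]non-8-ene (meso endoperoxide)
Conditions: O2, tetraphenylporphyrin (cat.), visible light, CH2Cl2, 0 °C
Reagents that add atoms: dioxygen, O=O
Why: Singlet-oxygen [4+2] photooxygenation of the cyclic diene should give the meso endoperoxide, placing the two C–O bonds (future C5 and C8) cis on one face.

Step 2
Reactants: 2 6,7-dioxabicyclo[3.2.2]non-8-ene
Product: 3 (R)-4-hydroxycyclohept-2-en-1-one
Conditions: 6'-hydroxy-9-O-acetyl cinchona-alkaloid base (5 mol %, the pseudoenantiomer that gives the R alcohol), CH2Cl2, 25 °C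
Reagents that add atoms: none
Why: Enantioselective Kornblum–DeLaMare rearrangement, in which the chiral amine base removes one of the two enantiotopic peroxide α-hydrogens (future C5) with O–O cleavage, so the untouched carbinol carbon C8 should emerge as one enantiomer chosen by the catalyst.

Step 3
Reactants: 3 (R)-4-hydroxycyclohept-2-en-1-one
Product: 4 (4R)-4-(2-bromo-1-ethoxyethoxy)cyclohept-2-en-1-one
Conditions: ethyl vinyl ether, N-bromosuccinimide, CH2Cl2, −40 to 0 °C
Reagents that add atoms: ethyl vinyl ether, C=COCC; N-bromosuccinimide, O=C1CCC(=O)N1Br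
Why: Haloacetalisation (Ueno–Stork bromoacetal formation), the bromonium ion of the enol ether being opened by the C8 hydroxyl; the new acetal centre forms unselectively and is erased in step 6.

Step 4
Reactants: 4 (4R)-4-(2-bromo-1-ethoxyethoxy)cyclohept-2-en-1-one
Product: 6 (4R)-4-(2-bromo-1-ethoxyethoxy)cyclohepta-2,6-dien-1-one, via silyl dienol ether 5 (not isolated)
Conditions: LiN(iPr)2, Me3SiCl, THF, −78 °C; then Pd(OAc)2 (0.2 equiv), O2, DMSO, 25 °C
Reagents that add atoms: none
Why: Saegusa–Ito dehydrogenation, in which kinetic α'-deprotonation at C1 gives the cross-conjugated silyl dienol ether and palladation with β-hydride elimination introduces C1=C10 without forming a stereocentre.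

Step 5
Reactants: 6 (4R)-4-(2-bromo-1-ethoxyethoxy)cyclohepta-2,6-dien-1-one
Product: 7 cis-fused ethoxy acetal enone (2-ethoxy-2,3,3a,4,8,8a-hexahydro-5H-cyclohepta[b]furan-5-one)
Conditions: Bu3SnH (slow addition), AIBN (cat.), benzene, 80 °C
Reagents that add atoms: none
Why: Ueno–Stork 5-exo-trig radical cyclisation, in which the primary radical (future C11) tethered to O-8 adds to C7 (β-carbon of the C6=C7 enone) and can only close cis, so C7 is set by C8 while the C1=C10 enone is kept.

Step 6
Reactants: 7 cis-fused ethoxy acetal enone
Product: 8 cis-fused enone lactone (3,3a,8,8a-tetrahydro-2H-cyclohepta[b]furan-2,5(4H)-dione)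
Conditions: CrO3, H2SO4, H2O, acetone, 0 °C
Reagents that add atoms: water, O
Why: Jones oxidation, the aqueous acid hydrolysing the ethyl acetal to the lactol that chromic acid oxidises to the γ-lactone, with the enone inert and no stereocentre touched.

Step 7
Reactants: 8 cis-fused enone lactone
Product: 10 keto acetal lactone (6-(dimethoxymethyl)-7-methylhexahydro-2H-cyclohepta[b]furan-2,5(3H)-dione), via silyl enol ether 9 (not isolated)
Conditions: Me2CuLi, Me3SiCl, THF, −78 °C; filter, evaporate; then HC(OMe)3, Me3SiOTf (0.05 equiv), CH2Cl2, −78 °C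
Reagents that add atoms: lithium dimethylcuprate, [Li+].C[Cu-]C; trimethyl orthoformate, COC(OC)OC
Why: Cuprate conjugate addition with silyl trapping, then Mukaiyama-type alkylation of the silyl enol ether by the dimethoxycarbenium ion; methyl should add to C10 on the face opposite the cis-fused lactone and the electrophile should enter at C1 anti to that methyl (also the stable arrangement α to the ketone).

Step 8
Reactants: 10 keto acetal lactone
Product: 11 tertiary alcohol (6-(dimethoxymethyl)-5-hydroxy-7-methyl-5-(prop-1-en-2-yl)octahydro-2H-cyclohepta[b]furan-2-one)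
Conditions: CH2=C(CH3)MgBr, CeCl3, THF, −78 °C
Reagents that add atoms: isopropenylmagnesium bromide, CC(=C)[Mg]Br
Why: Organocerium 1,2-addition to the ketone in preference to the lactone, attacking C5 from the face opposite both the C1 acetal and the lactone so that the hydroxyl lies cis to the lactone, as the ether bridge requires.

Step 9
Reactants: 11 tertiary alcohol
Product: 13 diazo lactone (3-diazo derivative of 11), via trifluoroacetyl lactone 12 (not isolated)
Conditions: LiN(SiMe3)2 (2.2 equiv), CF3CO2CH2CF3, THF, −78 °C; then 4-acetamidobenzenesulfonyl azide, Et3N, H2O, MeCN, 25 °C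
Reagents that add atoms: 4-acetamidobenzenesulfonyl azide, CC(=O)Nc1ccc(cc1)S(=O)(=O)N=[N+]=[N-]
Why: Detrifluoroacetylative Regitz diazo transfer, in which Claisen trifluoroacetylation of the lactone enolate activates C11 for diazo transfer with loss of the trifluoroacetyl group; no stereocentre is touched.

Step 10
Reactants: 13 diazo lactone
Product: 14 ether-bridged lactone acetal (O joins C5 to C11; C11–H)
Conditions: Rh2(OAc)4 (1 mol %), CH2Cl2, 25 °C, slow addition of 13
Reagents that add atoms: none
Why: Rhodium-carbenoid O–H insertion, the C11 carbenoid being captured by the tertiary C5 hydroxyl on the same face to close the five-membered ether (ring C); the two five-membered rings sharing C7–C11 can only be cis-fused, which fixes C11 with hydrogen outward.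

Step 11
Reactants: 14 ether-bridged lactone acetal
Product: 15 C11-methylated ether-bridged lactone acetal (2,2-dimethoxy-5,11-epoxy-2,3-seco-guai-3-en-12,8-olide)
Conditions: LiN(iPr)2, THF, −78 °C; CH3I, −78 °C, quench cold
Reagents that add atoms: iodomethane, CI
Why: Lactone enolate alkylation, the enolate carbon C11 being a ring-fusion atom of the cis-fused ether/lactone bicycle that can accept methyl only on its outer face, which gives the quaternary C11 in the required configuration.

Step 12
Reactants: 15 C11-methylated ether-bridged lactone acetal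
Product: 16 seco-aldehyde (5,11-epoxy-2-oxo-2,3-seco-guai-3-en-12,8-olide)
Conditions: pyridinium p-toluenesulfonate, acetone–H2O (9:1), 40 °C
Reagents that add atoms: water, O
Why: Mild acid-catalysed acetal hydrolysis should free the C2 aldehyde without ionising the tertiary allylic ether, and C1 keeps the trans arrangement that is also the more stable one α to the aldehyde.

Step 13
Reactants: 16 seco-aldehyde
Product: 19 2-O-acetyl-4-hydroxy-5,11-epoxyguaian-12,8-olide, via geminal diacetate 17 (not isolated), via dioxanylium ion 18 (not isolated)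
Conditions: Ac2O (3 equiv), Me3SiOTf (0.2 equiv), 2,6-di-tert-butylpyridine (0.3 equiv), CH2Cl2, −78 to −30 °C; then aq. NaHCO3, 0 °C
Reagents that add atoms: acetic anhydride, CC(=O)OC(C)=O; water, O
Why: Proposed new method: Ac2O/Me3SiOTf should convert the C2 aldehyde into the geminal diacetate 17 and ionise it to an O-acetyl oxocarbenium ion; the CH2 terminus (C3) of the 1,1-disubstituted alkene on C5 attacks it to form C2–C3 and a tertiary C4 cation, which the carbonyl oxygen of the C2 acetoxy group traps as the bridged 2-methyl-1,3-dioxan-2-ylium ion 18, opened by water to the cis-1,3-diol monoacetate 19 (the O-4 acetate, if formed, converges in step 14). The closest known reaction types are the Hosomi–Sakurai-type addition of π-nucleophiles to acylals, the type 2 carbonyl-ene/Prins cyclisation of γ,δ-unsaturated aldehydes and acyloxonium neighbouring-group participation, and their combination on a bridgehead allylic ether is what is new. Ring A closes in a 5-(π-endo)-exo-trig mode (C=O+ exocyclic, alkene endocyclic), formally the less favoured class but the one by which 1,4-diketones close to cyclopentenones and 2-(silylmethyl)allyl units to methylenecyclopentanols, while the temporary dioxanylium ring closes by six-membered oxygen capture of the cation. C2 is set in an envelope transition state with the acetoxy group trans to the C1–C10 bond (cis to H-1), and C4 is set by intramolecular delivery of oxygen from that acetoxy group, so O-4 must be cis to O-2 and C15 falls on the face of the ether oxygen; C1 (trans ring fusion) and C5 are already fixed. The step needs facial selectivity (bridge on the H-1 face, not on the face where it would sit under the ether/lactone cage) and chemoselectivity over ionisation of the tertiary allylic C5–O bond, proton loss and 1,2-shift at the C4 cation. The tether, the low temperature and the low basicity of the ether oxygen (α to the lactone carbonyl) should secure them.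

Step 14
Reactants: 19 2-O-acetyl-4-hydroxy-5,11-epoxyguaian-12,8-olide
Product: 20 2,4-dihydroxy-5,11-epoxyguaian-12,8-olide
Conditions: K2CO3 (0.2 equiv), MeOH, 0 °C
Reagents that add atoms: none
Why: Base-catalysed transesterification (methanolysis) should remove the acetate from the cis-1,3-diol, the hindered α-quaternary lactone opening more slowly and re-closing on work-up, with no stereocentre touched.

Step 15
Reactants: 20 2,4-dihydroxy-5,11-epoxyguaian-12,8-olide
Product: 21 2-O-angeloyl-4-hydroxy-5,11-epoxyguaian-12,8-olide (target)
Conditions: LiN(SiMe3)2 (1.1 equiv), THF, −78 °C; (Z)-2-methylbut-2-enoic anhydride, −78 to 0 °C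
Reagents that add atoms: (Z)-2-methylbut-2-enoic anhydride (angelic anhydride), C/C=C(/C)C(=O)OC(=O)/C(C)=C\C
Why: O-acylation of the lithium alkoxide of the secondary C2 hydroxyl with angelic anhydride, the tertiary C4 hydroxyl being too hindered to react and the anhydride/amide-base conditions avoiding Z to E isomerisation of the angelate.

**Compound list**
1 | cyclohepta-1,3-diene | C1=CC=CCCC1 | starting material
2 | 6,7-dioxabicyclo[3.2.2]non-8-ene (meso endoperoxide) | [C@@H]12C=C[C@@H](CCC1)OO2 | intermediate
3 | (R)-4-hydroxycyclohept-2-en-1-one | O=C1C=C[C@H](O)CCC1 | intermediate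
4 | (4R)-4-(2-bromo-1-ethoxyethoxy)cyclohept-2-en-1-one | O=C1C=C[C@H](OC(OCC)CBr)CCC1 | intermediate
5 | silyl dienol ether, [(5R)-5-(2-bromo-1-ethoxyethoxy)cyclohepta-1,6-dien-1-yl]oxytrimethylsilane | C[Si](C)(C)OC1=CCC[C@@H](OC(OCC)CBr)C=C1 | intermediate
6 | (4R)-4-(2-bromo-1-ethoxyethoxy)cyclohepta-2,6-dien-1-one | O=C1C=C[C@H](OC(OCC)CBr)CC=C1 | intermediate
7 | cis-fused ethoxy acetal enone (C5 ketone, C1=C10; 2-ethoxytetrahydrofuran fused at C7–C8) | O=C1C[C@H]2[C@@H](CC=C1)OC(OCC)C2 | intermediate
8 | cis-fused enone lactone (C5 ketone, C1=C10; γ-lactone fused at C7–C8) | O=C1C[C@H]2[C@@H](CC=C1)OC(=O)C2 | intermediate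
9 | silyl enol ether (C5(OSiMe3)=C1; C10 methyl trans to O-8) | C[Si](C)(C)OC=1C[C@H]2[C@@H](C[C@@H](C)C=1)OC(=O)C2 | intermediate
10 | keto acetal lactone (C1 dimethoxymethyl trans to C10 methyl) | O=C1C[C@H]2[C@@H](C[C@@H](C)[C@@H]1C(OC)OC)OC(=O)C2 | intermediate
11 | tertiary alcohol (C5 hydroxyl cis to the lactone, isopropenyl on C5) | C=C(C)[C@@]1(O)C[C@H]2[C@@H](C[C@@H](C)[C@@H]1C(OC)OC)OC(=O)C2 | intermediate
12 | trifluoroacetyl lactone (C11 trifluoroacetyl derivative of 11) | C=C(C)[C@@]1(O)C[C@H]2[C@@H](C[C@@H](C)[C@@H]1C(OC)OC)OC(=O)C2C(=O)C(F)(F)F | intermediate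
13 | diazo lactone (C11 diazo derivative of 11) | C=C(C)[C@@]1(O)C[C@H]2[C@@H](C[C@@H](C)[C@@H]1C(OC)OC)OC(=O)C2=[N+]=[N-] | intermediate
14 | ether-bridged lactone acetal (O joins C5 and C11; C11–H outward) | C=C(C)[C@@]23C[C@H]4[C@@H](C[C@@H](C)[C@@H]2C(OC)OC)OC(=O)[C@H]4O3 | intermediate
15 | 2,2-dimethoxy-5,11-epoxy-2,3-seco-guai-3-en-12,8-olide | C=C(C)[C@@]23C[C@H]4[C@@H](C[C@@H](C)[C@@H]2C(OC)OC)OC(=O)[C@@]4(C)O3 | intermediate
16 | 5,11-epoxy-2-oxo-2,3-seco-guai-3-en-12,8-olide (seco-aldehyde) | C=C(C)[C@@]23C[C@H]4[C@@H](C[C@@H](C)[C@@H]2C=O)OC(=O)[C@@]4(C)O3 | intermediate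
17 | geminal diacetate of 16 | C=C(C)[C@@]23C[C@H]4[C@@H](C[C@@H](C)[C@@H]2C(OC(C)=O)OC(C)=O)OC(=O)[C@@]4(C)O3 | intermediate
18 | 2-methyl-1,3-dioxan-2-ylium ion bridging O-2 and O-4 of closed ring A (triflate) | CC5=[O+][C@H]1C[C@@](C)(O5)[C@@]23C[C@H]4[C@@H](C[C@@H](C)[C@H]12)OC(=O)[C@@]4(C)O3.[O-]S(=O)(=O)C(F)(F)F | intermediate
19 | 2-O-acetyl-4-hydroxy-5,11-epoxyguaian-12,8-olide | CC(=O)O[C@H]1C[C@@](C)(O)[C@@]23C[C@H]4[C@@H](C[C@@H](C)[C@H]12)OC(=O)[C@@]4(C)O3 | intermediate
20 | 2,4-dihydroxy-5,11-epoxyguaian-12,8-olide (cis-1,3-diol) | O[C@H]1C[C@@](C)(O)[C@@]23C[C@H]4[C@@H](C[C@@H](C)[C@H]12)OC(=O)[C@@]4(C)O3 | intermediate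
21 | 2-O-angeloyl-4-hydroxy-5,11-epoxyguaian-12,8-olide, CNP0293659.1 (H-1, O-2, HO-4, H-7, H-8 and C14 on one face; ether O at C5, C11 and O-8 on the other) | C/C=C(/C)C(=O)O[C@H]1C[C@@](C)(O)[C@@]23C[C@H]4[C@@H](C[C@@H](C)[C@H]12)OC(=O)[C@@]4(C)O3 | target

Total step count: 15. Longest linear sequence: 15 steps (from cyclohepta-1,3-diene).

**Steps most likely to fail**

1. Step 13 (Proposed new method). The tertiary allylic C5–O bond may ionise instead of the acylal, the C4 cation may lose a proton or rearrange before capture, or the acetoxonium bridge may form on the wrong face. Fallback with known chemistry, setting out from 16 and coming back at 20: ozonolysis of the isopropenyl group (O3, CH2Cl2, −78 °C; Me2S) would give the keto aldehyde F1. Its methyl ketone is the only donor that can lead to a ring; soft enolisation (TiCl4, Bu3N, CH2Cl2, −78 °C) would close ring A by intramolecular titanium aldol addition to the hydroxy ketone F2. CH3MgBr/CeCl3 (THF, −78 °C) would then add to the C4 ketone anti to the C2 alkoxide to give diol 20.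

2. Step 10. The carbenoid may be diverted to cyclopropanation of the isopropenyl group or to a [2,3]-shift of the allylic oxonium ylide instead of O–H insertion. Fallback setting out from 11 and coming back at 14 (it replaces steps 9 and 10): double deprotonation (LiN(SiMe3)2, 2.2 equiv, THF, −78 °C) and iodination of the lactone enolate with I2 on its outer face would give the α-iodo lactone F3. On warming with DMPU the tertiary alkoxide should displace iodide from the inner face (intramolecular Williamson etherification with inversion) to give 14.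

3. Step 7. Methyl may be delivered to the lactone face, or with poor facial discrimination, because the controlling ring fusion is two bonds away. Fallback setting out from 8 and coming back at 9: the cuprate adduct would be taken on as the silyl enol ether F4 whatever its C10 configuration and dehydrogenated (Pd(OAc)2 0.2 equiv, O2, DMSO) to the β-methyl enone F5. C10 would then be set by conjugate hydride delivery ([(Ph3P)CuH]6, Me3SiCl, THF, −40 °C), which enters from the face the methyl group preferred and so gives the opposite, required configuration in silyl enol ether 9.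

**Further compounds**
F1 | step 13 | keto aldehyde (C5 acetyl, C1 formyl on the ether/lactone cage) | CC(=O)[C@@]23C[C@H]4[C@@H](C[C@@H](C)[C@@H]2C=O)OC(=O)[C@@]4(C)O3
F2 | step 13 | hydroxy ketone (ring A closed; 2-hydroxy-4-oxo-15-nor-5,11-epoxyguaian-12,8-olide) | O[C@H]1CC(=O)[C@@]23C[C@H]4[C@@H](C[C@@H](C)[C@H]12)OC(=O)[C@@]4(C)O3
F3 | step 10 | α-iodo lactone (C11 iodide of 11, iodine on the outer face) | C=C(C)[C@@]1(O)C[C@H]2[C@@H](C[C@@H](C)[C@@H]1C(OC)OC)OC(=O)[C@@H]2I
F4 | step 7 | silyl enol ether of the cuprate adduct (C10 configuration open) | C[Si](C)(C)OC=1C[C@H]2[C@@H](CC(C)C=1)OC(=O)C2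
F5 | step 7 | β-methyl enone (C5 ketone, C1=C10 bearing the methyl group, cis-fused lactone) | O=C1C[C@H]2[C@@H](CC(C)=C1)OC(=O)C2
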